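**Plan**
- Feature: with C1 the guaiacyl benzylic carbon and C7 the catechol benzylic carbon, the C3 carbonyl oxygen is 1,3 to the C5 hydroxyl. An H–SiMe2–O unit on the C5 oxygen can therefore add across a C2≡C3 alkyne through a five-membered ring (O, Si, C3, C4, C5), and the new C3–Si bond is later exchanged for C3=O.
- Retrosynthetic cuts, in order: the three O–benzyl bonds; C3=O back to C3–Si and the C2≡C3 alkyne; C3–C4 (lithium acetylide plus terminal epoxide); C1–C2 (benzylic bromide plus ethynyl Grignard); C6–C7 (benzylic bromide plus allyl Grignard).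
- Forward: the C4–C7 epoxide arm is made from 3,4-bis(benzyloxy)benzaldehyde and the C1–C3 propargyl arene arm from O-benzylvanillin. They are joined at C3–C4, the alcohol is silylated, the oxasilolane (the only ring formed) is closed and then opened oxidatively, and the phenols are freed.
- Stereochemistry: C5 (S) comes from hydrolytic kinetic resolution of the terminal epoxide. The acetylide attacks the CH2 terminus and no later step breaks a bond at C5.

Key step: step 11

Remark: chain compounds are numbered C1 (guaiacyl end) to C7 (catechol end) as in the target; aldehydes 1 and 8 and the Grignard solutions 4 and 11 are taken as purchased.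

**Route**

Step 1
Reactants: 1 3,4-bis(benzyloxy)benzaldehyde
Product: 2 [3,4-bis(benzyloxy)phenyl]methanol
Conditions: NaBH4, MeOH–THF, 0 °C to rt
Reagents that add atoms: none
Why: NaBH4 reduction of an aryl aldehyde to the benzylic alcohol is chemoselective, and aryl benzyl ethers are inert to borohydride.

Step 2
Reactants: 2 [3,4-bis(benzyloxy)phenyl]methanol
Product: 3 1,2-bis(benzyloxy)-4-(bromomethyl)benzene
Conditions: PBr3, CH2Cl2, 0 °C; used without storage
Reagents that add atoms: phosphorus tribromide BrP(Br)Br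
Why: PBr3 converts the electron-rich benzylic alcohol into the bromide through a phosphite ester and bromide displacement (alcohol-to-bromide substitution) without cleaving aryl benzyl ethers.

Step 3
Reactants: 3 1,2-bis(benzyloxy)-4-(bromomethyl)benzene; 4 allylmagnesium bromide
Product: 5 1,2-bis(benzyloxy)-4-(but-3-en-1-yl)benzene
Conditions: allylMgBr (Et2O solution), THF, 0 °C to rt
Reagents that add atoms: none
Why: Nucleophilic substitution of a reactive benzylic bromide by an allyl Grignard reagent (sp3–sp3 Grignard coupling) forms the C6–C7 bond and should give the homoallyl arene, the ethers being inert to organomagnesium.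

Step 4
Reactants: 5 1,2-bis(benzyloxy)-4-(but-3-en-1-yl)benzene
Product: 6 rac-2-{2-[3,4-bis(benzyloxy)phenyl]ethyl}oxirane
Conditions: mCPBA, CH2Cl2, 0 °C to rt; NaHCO3 wash
Reagents that add atoms: 3-chloroperoxybenzoic acid O=C(OO)c1cccc(Cl)c1
Why: Prilezhaev epoxidation of the monosubstituted alkene is a concerted oxygen transfer that should leave the alkoxy arene alone under these mild conditions; the epoxide is racemic at this stage.

Step 5
Reactants: 6 rac-2-{2-[3,4-bis(benzyloxy)phenyl]ethyl}oxirane
Product: 7 (2S)-2-{2-[3,4-bis(benzyloxy)phenyl]ethyl}oxirane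
Conditions: (S,S)-(salen)Co(OAc) (0.5 mol%; salen = N,N'-bis(3,5-di-tert-butylsalicylidene)cyclohexane-1,2-diaminate, trivalent cobalt), H2O (0.55 equiv), minimal THF, 0 °C to rt; chromatography
Reagents that add atoms: none
Why: In the Jacobsen hydrolytic kinetic resolution the (S,S) cobalt salen complex hydrolyses the (R)-epoxide much faster than the (S)-epoxide in a bimetallic ring opening, so the (S)-epoxide carrying the future C5 stereocenter should be recovered in high enantiomeric purity and separated from the polar (R)-diol.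

Step 6
Reactants: 8 4-(benzyloxy)-3-methoxybenzaldehyde
Product: 9 [4-(benzyloxy)-3-methoxyphenyl]methanol
Conditions: NaBH4, MeOH–THF, 0 °C to rt
Reagents that add atoms: none
Why: Borohydride reduction of the aryl aldehyde is chemoselective and leaves the benzyl and methyl ethers untouched.

Step 7
Reactants: 9 [4-(benzyloxy)-3-methoxyphenyl]methanol
Product: 10 1-(benzyloxy)-4-(bromomethyl)-2-methoxybenzene
Conditions: PBr3, CH2Cl2, 0 °C; used without storage
Reagents that add atoms: phosphorus tribromide BrP(Br)Br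
Why: Alcohol-to-bromide substitution with PBr3 is standard for para-alkoxybenzylic alcohols, and the labile bromide is carried on directly.

Step 8
Reactants: 10 1-(benzyloxy)-4-(bromomethyl)-2-methoxybenzene; 11 ethynylmagnesium bromide
Product: 12 1-(benzyloxy)-2-methoxy-4-(prop-2-yn-1-yl)benzene
Conditions: HC≡CMgBr (THF solution, 2.5 equiv), CuBr (10 mol%), THF, 0 °C to 50 °C
Reagents that add atoms: none
Why: Copper-catalysed substitution of a benzylic bromide by an alkynyl Grignard reagent forms the C1–C2 bond, and the excess of ethynylmagnesium bromide should suppress a second benzylation.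

Step 9
Reactants: 12 1-(benzyloxy)-2-methoxy-4-(prop-2-yn-1-yl)benzene; 7 (2S)-2-{2-[3,4-bis(benzyloxy)phenyl]ethyl}oxirane
Product: 14 (5S)-1-[4-(benzyloxy)-3-methoxyphenyl]-7-[3,4-bis(benzyloxy)phenyl]hept-2-yn-5-ol, via lithium acetylide 13 (not isolated)
Conditions: 12 (1.4 equiv), n-BuLi (1.35 equiv), THF, −78 °C; BF3·OEt2 (1.4 equiv); then 7 (1.0 equiv), −78 °C; aq. NH4Cl
Reagents that add atoms: none
Why: In this Yamaguchi–Hirao alkynylation the acetylide made by deprotonating the sp C–H opens the BF3-activated terminal epoxide at its unsubstituted carbon by SN2, forming C3–C4 without touching the C5–O bond, so the (S) configuration is retained.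

Step 10
Reactants: 14 (5S)-1-[4-(benzyloxy)-3-methoxyphenyl]-7-[3,4-bis(benzyloxy)phenyl]hept-2-yn-5-ol
Product: 15 {[(5S)-1-[4-(benzyloxy)-3-methoxyphenyl]-7-[3,4-bis(benzyloxy)phenyl]hept-2-yn-5-yl]oxy}dimethylsilane
Conditions: (HMe2Si)2NH (excess, neat), 50 °C; volatiles removed under vacuum
Reagents that add atoms: 1,1,3,3-tetramethyldisilazane C[SiH](C)N[SiH](C)C
Why: Silyl transfer from the disilazane to the secondary alcohol (silylation with loss of ammonia) needs no base or salt, and stripping the volatile reagent and ammonia should leave a silyl ether fit for platinum catalysis.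

Step 11
Reactants: 15 {[(5S)-1-[4-(benzyloxy)-3-methoxyphenyl]-7-[3,4-bis(benzyloxy)phenyl]hept-2-yn-5-yl]oxy}dimethylsilane
Product: 16 (5S)-3-{(E)-2-[4-(benzyloxy)-3-methoxyphenyl]ethylidene}-5-{2-[3,4-bis(benzyloxy)phenyl]ethyl}-2,2-dimethyl-1,2-oxasilolane
Conditions: Pt2[(CH2=CHSiMe2)2O]3 (Karstedt catalyst, zerovalent platinum, 0.5 mol% Pt), THF, 0.02 M, rt
Reagents that add atoms: none
Why: Zerovalent platinum inserts into the Si–H bond, the tethered alkyne inserts into Pt–H (Chalk–Harrod cycle) and C–Si reductive elimination places H on C2 and Si on C3 from the same face; the closest known reaction type is the platinum-catalysed intramolecular hydrosilylation of homopropargylic hydrodimethylsilyl ethers. The ring closes in the 5-exo-dig mode to the 1,2-oxasilolane made of O, Si, C3, C4 and C5, with the C2=C3 bond exocyclic and E (H cis to Si). No stereocenter is created, and C5 is a spectator because no bond to it is touched. The step needs silicon at C3 rather than C2: the three-atom O–Si–H tether reaches C3 easily, whereas syn addition in the 6-endo sense would place an E double bond inside a six-membered ring. It also needs intramolecular addition to outrun intermolecular addition, which dilution and the five-membered transition state should secure; the benzyl ethers and arenes are inert to the catalyst.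

Step 12
Reactants: 16 (5S)-3-{(E)-2-[4-(benzyloxy)-3-methoxyphenyl]ethylidene}-5-{2-[3,4-bis(benzyloxy)phenyl]ethyl}-2,2-dimethyl-1,2-oxasilolane
Product: 18 (5S)-1-[4-(benzyloxy)-3-methoxyphenyl]-7-[3,4-bis(benzyloxy)phenyl]-5-hydroxyheptan-3-one, via C3 enol 17 (not isolated)
Conditions: 30% aq. H2O2, KF, KHCO3, THF–MeOH (1:1), rt
Reagents that add atoms: hydrogen peroxide OO
Why: In the Tamao–Fleming oxidation fluoride-activated silicon takes up hydroperoxide, the alkenyl group migrates from Si to O with retention, and hydrolysis of both Si–O bonds frees the C5 hydroxyl and the C3 enol, which tautomerises to the ketone in a bicarbonate medium that should spare the β-hydroxy ketone and the C5 configuration.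

Step 13
Reactants: 18 (5S)-1-[4-(benzyloxy)-3-methoxyphenyl]-7-[3,4-bis(benzyloxy)phenyl]-5-hydroxyheptan-3-one
Product: 19 (5S)-7-(3,4-dihydroxyphenyl)-5-hydroxy-1-(4-hydroxy-3-methoxyphenyl)heptan-3-one (3''-demethylhexahydrocurcumin)
Conditions: H2 (1 atm), Pd/C (10 wt% Pd), EtOAc–MeOH, rt
Reagents that add atoms: none
Why: Palladium-catalysed hydrogenolysis cleaves the three aryl benzyl ethers while the dialkyl ketone, the secondary alcohol and the C5 stereocenter should remain untouched.

**Compound list**
1 | 3,4-bis(benzyloxy)benzaldehyde | O=Cc1ccc(OCc2ccccc2)c(OCc2ccccc2)c1 | starting material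
2 | [3,4-bis(benzyloxy)phenyl]methanol | OCc1ccc(OCc2ccccc2)c(OCc2ccccc2)c1 | intermediate
3 | 1,2-bis(benzyloxy)-4-(bromomethyl)benzene | BrCc1ccc(OCc2ccccc2)c(OCc2ccccc2)c1 | intermediate
4 | allylmagnesium bromide | C=CC[Mg]Br | starting material
5 | 1,2-bis(benzyloxy)-4-(but-3-en-1-yl)benzene | C=CCCc1ccc(OCc2ccccc2)c(OCc2ccccc2)c1 | intermediate
6 | rac-2-{2-[3,4-bis(benzyloxy)phenyl]ethyl}oxirane | C1OC1CCc1ccc(OCc2ccccc2)c(OCc2ccccc2)c1 | intermediate
7 | (2S)-2-{2-[3,4-bis(benzyloxy)phenyl]ethyl}oxirane | C1O[C@H]1CCc1ccc(OCc2ccccc2)c(OCc2ccccc2)c1 | intermediate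
8 | 4-(benzyloxy)-3-methoxybenzaldehyde | COc1cc(C=O)ccc1OCc1ccccc1 | starting material
9 | [4-(benzyloxy)-3-methoxyphenyl]methanol | COc1cc(CO)ccc1OCc1ccccc1 | intermediate
10 | 1-(benzyloxy)-4-(bromomethyl)-2-methoxybenzene | COc1cc(CBr)ccc1OCc1ccccc1 | intermediate
11 | ethynylmagnesium bromide | C#C[Mg]Br | starting material
12 | 1-(benzyloxy)-2-methoxy-4-(prop-2-yn-1-yl)benzene | COc1cc(CC#C)ccc1OCc1ccccc1 | intermediate
13 | {3-[4-(benzyloxy)-3-methoxyphenyl]prop-1-yn-1-yl}lithium | COc1cc(CC#C[Li])ccc1OCc1ccccc1 | intermediate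
14 | (5S)-1-[4-(benzyloxy)-3-methoxyphenyl]-7-[3,4-bis(benzyloxy)phenyl]hept-2-yn-5-ol | COc1cc(CC#CC[C@@H](O)CCc2ccc(OCc3ccccc3)c(OCc3ccccc3)c2)ccc1OCc1ccccc1 | intermediate
15 | {[(5S)-1-[4-(benzyloxy)-3-methoxyphenyl]-7-[3,4-bis(benzyloxy)phenyl]hept-2-yn-5-yl]oxy}dimethylsilane | COc1cc(CC#CC[C@@H](O[SiH](C)C)CCc2ccc(OCc3ccccc3)c(OCc3ccccc3)c2)ccc1OCc1ccccc1 | intermediate
16 | (5S)-3-{(E)-2-[4-(benzyloxy)-3-methoxyphenyl]ethylidene}-5-{2-[3,4-bis(benzyloxy)phenyl]ethyl}-2,2-dimethyl-1,2-oxasilolane | COc1cc(C/C=C2\C[C@H](CCc3ccc(OCc4ccccc4)c(OCc4ccccc4)c3)O[Si]2(C)C)ccc1OCc1ccccc1 | intermediate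
17 | (2E,5S)-1-[4-(benzyloxy)-3-methoxyphenyl]-7-[3,4-bis(benzyloxy)phenyl]hept-2-ene-3,5-diol | COc1cc(C/C=C(O)\C[C@@H](O)CCc2ccc(OCc3ccccc3)c(OCc3ccccc3)c2)ccc1OCc1ccccc1 | intermediate
18 | (5S)-1-[4-(benzyloxy)-3-methoxyphenyl]-7-[3,4-bis(benzyloxy)phenyl]-5-hydroxyheptan-3-one | COc1cc(CCC(=O)C[C@@H](O)CCc2ccc(OCc3ccccc3)c(OCc3ccccc3)c2)ccc1OCc1ccccc1 | intermediate
19 | (5S)-7-(3,4-dihydroxyphenyl)-5-hydroxy-1-(4-hydroxy-3-methoxyphenyl)heptan-3-one | COc1cc(CCC(=O)C[C@@H](O)CCc2ccc(O)c(O)c2)ccc1O | target

**Count**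
Total steps: 13. Longest linear sequence: 10 (steps 1–5 and 9–13).

**Steps most likely to fail**

Step 11. The ring closure could lose out to intermolecular Si–H addition (oligomerisation), to catalyst poisoning by residual amine from step 10, or to hydrolytic loss of the Si–H ether before cyclisation. The fallback keeps an oxygen tether from C5 but delivers oxygen to C3 directly. It sets out from 14. Boc2O and catalytic DMAP in MeCN should give tert-butyl (5S)-1-[4-(benzyloxy)-3-methoxyphenyl]-7-[3,4-bis(benzyloxy)phenyl]hept-2-yn-5-yl carbonate F1. Ph3PAuNTf2 (monovalent gold, 2 mol%) in CH2Cl2 at rt should then trigger 6-exo-dig attack of the carbonate carbonyl on C3 with loss of 2-methylpropene, giving (4Z,6S)-4-{2-[4-(benzyloxy)-3-methoxyphenyl]ethylidene}-6-{2-[3,4-bis(benzyloxy)phenyl]ethyl}-1,3-dioxan-2-one F2. Methanolysis (catalytic K2CO3, MeOH, 0 °C) opens the enol carbonate and the route is rejoined at 18.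

Step 8. Under the basic, warm Grignard conditions the 3-arylpropyne may undergo propargyl–allenyl prototropy, and its own acetylide may be benzylated a second time. The fallback reverses the order of bond formation. It sets out from 7, which is opened with LiC≡CH·H2NCH2CH2NH2 in DMSO at rt to (3S)-1-[3,4-bis(benzyloxy)phenyl]hex-5-yn-3-ol F3. Copper-mediated benzylation of this terminal alkyne with bromide 10 (CuI 10 mol%, Cs2CO3, MeCN, rt) forms C1–C2 last under carbonate base and comes back to the route at 14, bypassing steps 8 and 9.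

Step 12. Fluoride and base may protodesilylate the alkenyl–silicon bond before oxygen is transferred, or may promote dehydration or retro-aldol cleavage of the β-hydroxy ketone as it forms. The fallback avoids fluoride and base. It sets out from 16, which is epoxidised with mCPBA (CH2Cl2, 0 °C) to the α,β-epoxysilane (6S)-2-[4-(benzyloxy)-3-methoxybenzyl]-6-{2-[3,4-bis(benzyloxy)phenyl]ethyl}-4,4-dimethyl-1,5-dioxa-4-silaspiro[2.4]heptane F4, a mixture of epoxide diastereomers. Dilute H2SO4 in aqueous THF at 0 °C should let water open the epoxide at the silicon-bearing C3; Peterson-type β-elimination then gives the C3 enol and, after Si–O hydrolysis, the route is rejoined at 18.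

**Further compounds**
F1 | step 11 | tert-butyl (5S)-1-[4-(benzyloxy)-3-methoxyphenyl]-7-[3,4-bis(benzyloxy)phenyl]hept-2-yn-5-yl carbonate | COc1cc(CC#CC[C@@H](OC(=O)OC(C)(C)C)CCc2ccc(OCc3ccccc3)c(OCc3ccccc3)c2)ccc1OCc1ccccc1
F2 | step 11 | (4Z,6S)-4-{2-[4-(benzyloxy)-3-methoxyphenyl]ethylidene}-6-{2-[3,4-bis(benzyloxy)phenyl]ethyl}-1,3-dioxan-2-one | COc1cc(C/C=C2\OC(=O)O[C@@H](CCc3ccc(OCc4ccccc4)c(OCc4ccccc4)c3)C2)ccc1OCc1ccccc1
F3 | step 8 | (3S)-1-[3,4-bis(benzyloxy)phenyl]hex-5-yn-3-ol | C#CC[C@@H](O)CCc1ccc(OCc2ccccc2)c(OCc2ccccc2)c1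
F4 | step 12 | (6S)-2-[4-(benzyloxy)-3-methoxybenzyl]-6-{2-[3,4-bis(benzyloxy)phenyl]ethyl}-4,4-dimethyl-1,5-dioxa-4-silaspiro[2.4]heptane | COc1cc(CC2OC23C[C@H](CCc4ccc(OCc5ccccc5)c(OCc5ccccc5)c4)O[Si]3(C)C)ccc1OCc1ccccc1
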